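**Retrosynthetic overview**
- Ring C (the pyranone) is closed last: the O1–C2 aryl ether comes from an open-chain triol by intramolecular Mitsunobu reaction; rings A and B are bought as arenes.
- C3–C1' (quaternary carbinol carbon to ring B): photostimulated radical-chain arylation of a dioxolanyl aryl ketone enolate with the ring B aryl iodide.
- Stereocentre: the D-glycerate centre sets a tert-butyl acetal carbon, which in turn directs the arylation, so the original carbon is regenerated as C3 (R).
- C4–C4a: acyl substitution of the glycerate-derived ester by lithiated tris-MOM phloroglucinol.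
- Ring B: O-prenylation, aromatic Claisen rearrangement (reverse prenyl), MOM capping, Br to I exchange.

Assumption: the given SMILES is read as the (3R) enantiomer (priorities OH > C4 > C2 > aryl), and phloroglucinol, methyl (R)-2,2-dimethyl-1,3-dioxolane-4-carboxylate (D-glycerate acetonide), 4-bromo-3-methoxyphenol and prenyl bromide are catalogue chemicals.

**Step 1**
Reactants: 1 phloroglucinol
Product: 2 1,3,5-tris(methoxymethoxy)benzene
Conditions: MOMCl (3.6 equiv), i-Pr2NEt (4 equiv), CH2Cl2, 0 °C to rt
Reagents that add atoms: chloromethyl methyl ether (MOMCl), COCCl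
Why: Williamson-type O-alkylation of the three phenols by the hard electrophile MOMCl under amine base gives the tris-acetal ether, with O- rather than C-alkylation.

**Step 2**
Reactants: 3 methyl (R)-2,2-dimethyl-1,3-dioxolane-4-carboxylate
Product: 5 methyl (2R,4R)-2-tert-butyl-1,3-dioxolane-4-carboxylate, via methyl (R)-glycerate 4 (not isolated)
Conditions: TsOH·H2O (5 mol%), MeOH, rt, evaporate; then t-BuCHO (3 equiv), TsOH·H2O (cat.), pentane, reflux, Dean–Stark; chromatography to isolate the cis isomer
Reagents that add atoms: pivalaldehyde, CC(C)(C)C=O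
Why: Acid-catalysed acetal exchange under thermodynamic control leaves the bought (R) centre (C4) untouched and biases the new acetal carbon C2 toward the cis (2R,4R) dioxolane (expected major, modest ratio), which must be separated from the trans (2S,4R) isomer because the C2 configuration alone steers step 7 and so fixes the final enantiomeric purity (trans material is re-equilibrated and recycled).

**Step 3**
Reactants: 2 1,3,5-tris(methoxymethoxy)benzene; 5 methyl (2R,4R)-2-tert-butyl-1,3-dioxolane-4-carboxylate
Product: 7 [(2R,4R)-2-tert-butyl-1,3-dioxolan-4-yl][2,4,6-tris(methoxymethoxy)phenyl]methanone, via aryllithium 6 (not isolated)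
Conditions: 2 (1.3 equiv), n-BuLi (1.25 equiv), THF, 0 °C, 1 h; then 5, −78 °C, 1 h; sat. aq. NH4Cl at −78 °C
Reagents that add atoms: none
Why: Directed ortho-lithiation between two MOM ethers followed by acyl substitution on the α-alkoxy ester stops at the ketone because the chelated tetrahedral adduct survives at −78 °C and the doubly ortho-substituted aryl ketone resists a second addition; any epimerisation at C4 is harmless since C4 is planarised in step 7 and only C2 carries the stereochemical information.

**Step 4**
Reactants: 8 4-bromo-3-methoxyphenol; 9 prenyl bromide (1-bromo-3-methylbut-2-ene)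
Product: 10 1-bromo-2-methoxy-4-[(3-methylbut-2-en-1-yl)oxy]benzene
Conditions: K2CO3, acetone, reflux
Reagents that add atoms: none
Why: Williamson ether synthesis, SN2 attack of the phenoxide on the primary allylic bromide.

**Step 5**
Reactants: 10 1-bromo-2-methoxy-4-[(3-methylbut-2-en-1-yl)oxy]benzene
Product: 12 1-bromo-2-methoxy-4-(methoxymethoxy)-5-(2-methylbut-3-en-2-yl)benzene, via Claisen phenol 11 (not isolated)
Conditions: PhNEt2, 190 °C (sealed tube), 4 h; cool to 0 °C, CH2Cl2, i-Pr2NEt, MOMCl, rt
Reagents that add atoms: chloromethyl methyl ether (MOMCl), COCCl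
Why: Aromatic Claisen rearrangement ([3,3]) delivers the inverted 1,1-dimethylallyl group to the less hindered ortho carbon (para to OMe, with the para position blocked by Br), and immediate MOM capping of the phenol suppresses abnormal Claisen rearrangement and cyclisation of the ortho-allylphenol.

**Step 6**
Reactants: 12 1-bromo-2-methoxy-4-(methoxymethoxy)-5-(2-methylbut-3-en-2-yl)benzene
Product: 13 1-iodo-2-methoxy-4-(methoxymethoxy)-5-(2-methylbut-3-en-2-yl)benzene
Conditions: NaI (2 equiv), CuI (5 mol%), MeNHCH2CH2NHMe (10 mol%), 1,4-dioxane, 110 °C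
Reagents that add atoms: sodium iodide, [Na+].[I-]
Why: Copper-catalysed aromatic Finkelstein halogen exchange, driven by precipitation of NaBr, supplies the iodide as the faster electron acceptor needed for the chain in step 7.

**Step 7**
Reactants: 7 [(2R,4R)-2-tert-butyl-1,3-dioxolan-4-yl][2,4,6-tris(methoxymethoxy)phenyl]methanone; 13 1-iodo-2-methoxy-4-(methoxymethoxy)-5-(2-methylbut-3-en-2-yl)benzene
Product: 15 [(2R,4R)-2-tert-butyl-4-[2-methoxy-4-(methoxymethoxy)-5-(2-methylbut-3-en-2-yl)phenyl]-1,3-dioxolan-4-yl][2,4,6-tris(methoxymethoxy)phenyl]methanone, via potassium enolate 14 (not isolated)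
Conditions: 7 (1.5 equiv), KN(SiMe3)2 (1.45 equiv), THF, −78 °C; then liquid NH3/THF (3:1), 13 (1.0 equiv), hν (390 nm LEDs), −45 °C, Ar; chromatography removes the C4 epimer
Reagents that add atoms: none
Why: Proposed new method: a photostimulated radical-chain (SRN1) α-arylation of a self-regenerating chiral-acetal enolate, in which light-induced electron transfer from enolate 14 (or its charge-transfer complex with 13) to the aryl iodide gives, after loss of iodide, the ring B aryl radical, which couples at the exocyclic enolate carbon C4 on the face anti to the tert-butyl group at C2 (an early, sterically tolerant radical–anion coupling suited to a congested quaternary centre), and the resulting ketyl radical anion hands its electron to the next molecule of 13 to carry the chain; the in-ring C5–O bond lies near the nodal plane of the enolate so β-elimination is slow at −45 °C, the product has no α-hydrogen and cannot be arylated again, the neutral product does not absorb at 390 nm, and the new C4 (R) centre is thus set by the acetal centre that the glycerate centre set in step 2; the closest known reactions are the photostimulated SRN1 arylation of simple ketone enolates in liquid ammonia and the anti-selective alkylation of 2-tert-butyl-1,3-dioxolane enolates with exocyclic double bonds, which have not been combined.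

**Step 8**
Reactants: 15 [(2R,4R)-2-tert-butyl-4-[2-methoxy-4-(methoxymethoxy)-5-(2-methylbut-3-en-2-yl)phenyl]-1,3-dioxolan-4-yl][2,4,6-tris(methoxymethoxy)phenyl]methanone
Product: 16 (2R)-2,3-dihydroxy-2-[4-hydroxy-2-methoxy-5-(2-methylbut-3-en-2-yl)phenyl]-1-(2,4,6-trihydroxyphenyl)propan-1-one
Conditions: HCl (1.25 M in MeOH), 45 °C, Ar
Reagents that add atoms: none
Why: Acid-catalysed transacetalisation to methanol removes the four MOM ethers (as dimethoxymethane, which keeps formaldehyde away from the phloroglucinol ring) and the pivalaldehyde acetal, while the tertiary carbinol keeps its configuration because ionisation next to the carbonyl is disfavoured and the monosubstituted alkene is not protonated under these mild conditions.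

**Step 9**
Reactants: 16 (2R)-2,3-dihydroxy-2-[4-hydroxy-2-methoxy-5-(2-methylbut-3-en-2-yl)phenyl]-1-(2,4,6-trihydroxyphenyl)propan-1-one
Product: 17 (3R)-3,5,7-trihydroxy-3-[4-hydroxy-2-methoxy-5-(2-methylbut-3-en-2-yl)phenyl]-2,3-dihydro-4H-chromen-4-one (CNP0142880.1)
Conditions: PPh3 (1.3 equiv), DIAD (1.3 equiv), THF (0.01 M), 0 °C to rt
Reagents that add atoms: none
Why: Intramolecular Mitsunobu etherification activates the primary alcohol as its alkoxyphosphonium, which is displaced by an acidic ortho-phenol of ring A in a 6-exo-tet closure (either ortho OH gives the same product), and the tertiary carbinol centre is not involved and stays (R).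

**Compound list**
1 | phloroglucinol (benzene-1,3,5-triol) | Oc1cc(O)cc(O)c1 | starting material
2 | 1,3,5-tris(methoxymethoxy)benzene | COCOc1cc(OCOC)cc(OCOC)c1 | intermediate
3 | methyl (R)-2,2-dimethyl-1,3-dioxolane-4-carboxylate | COC(=O)[C@H]1COC(C)(C)O1 | starting material
4 | methyl (R)-2,3-dihydroxypropanoate (methyl D-glycerate) | COC(=O)[C@H](O)CO | intermediate
5 | methyl (2R,4R)-2-tert-butyl-1,3-dioxolane-4-carboxylate (cis) | COC(=O)[C@H]1CO[C@@H](C(C)(C)C)O1 | intermediate
6 | 2,4,6-tris(methoxymethoxy)phenyllithium | [Li]c1c(OCOC)cc(OCOC)cc1OCOC | intermediate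
7 | [(2R,4R)-2-tert-butyl-1,3-dioxolan-4-yl][2,4,6-tris(methoxymethoxy)phenyl]methanone | COCOc1cc(OCOC)cc(OCOC)c1C(=O)[C@H]1CO[C@@H](C(C)(C)C)O1 | intermediate
8 | 4-bromo-3-methoxyphenol | COc1cc(O)ccc1Br | starting material
9 | prenyl bromide (1-bromo-3-methylbut-2-ene) | CC(C)=CCBr | starting material
10 | 1-bromo-2-methoxy-4-[(3-methylbut-2-en-1-yl)oxy]benzene | COc1cc(OCC=C(C)C)ccc1Br | intermediate
11 | 4-bromo-5-methoxy-2-(2-methylbut-3-en-2-yl)phenol | COc1cc(O)c(C(C)(C)C=C)cc1Br | intermediate
12 | 1-bromo-2-methoxy-4-(methoxymethoxy)-5-(2-methylbut-3-en-2-yl)benzene | COCOc1cc(OC)c(Br)cc1C(C)(C)C=C | intermediate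
13 | 1-iodo-2-methoxy-4-(methoxymethoxy)-5-(2-methylbut-3-en-2-yl)benzene | COCOc1cc(OC)c(I)cc1C(C)(C)C=C | intermediate
14 | potassium enolate of 7, (2R) at the acetal carbon, exocyclic enolate geometry not defined | [K+].[O-]C(=C1CO[C@@H](C(C)(C)C)O1)c1c(OCOC)cc(OCOC)cc1OCOC | intermediate
15 | [(2R,4R)-2-tert-butyl-4-[2-methoxy-4-(methoxymethoxy)-5-(2-methylbut-3-en-2-yl)phenyl]-1,3-dioxolan-4-yl][2,4,6-tris(methoxymethoxy)phenyl]methanone (ring B aryl trans to tert-butyl) | COCOc1cc(OCOC)cc(OCOC)c1C(=O)[C@@]1(c2cc(C(C)(C)C=C)c(OCOC)cc2OC)CO[C@@H](C(C)(C)C)O1 | intermediate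
16 | (2R)-2,3-dihydroxy-2-[4-hydroxy-2-methoxy-5-(2-methylbut-3-en-2-yl)phenyl]-1-(2,4,6-trihydroxyphenyl)propan-1-one | Oc1cc(O)c(C(=O)[C@](O)(CO)c2cc(C(C)(C)C=C)c(O)cc2OC)c(O)c1 | intermediate
17 | (3R)-3,5,7-trihydroxy-3-[4-hydroxy-2-methoxy-5-(2-methylbut-3-en-2-yl)phenyl]-2,3-dihydro-4H-chromen-4-one | C=CC(C)(C)c1cc([C@@]2(O)COc3cc(O)cc(O)c3C2=O)c(OC)cc1O | target

**Totals**
Total step count: 9 (the telescoped operations in steps 2, 3, 5 and 7 are counted once each).
Longest linear sequence: 6 steps (steps 4, 5, 6, 7, 8, 9, from 4-bromo-3-methoxyphenol).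

**Three steps most likely to fail**

Step 7 (the new photochemical arylation). The chain may be short, through slow initiation, hydrogen abstraction by the aryl radical, or fragmentation of the α-alkoxy ketyl, and the anti/syn ratio may be only moderate. The fallback uses known chemistry and sets out from 7, taking bromide 12 directly. Ketone 7 is converted with LiN(i-Pr)2 and Me3SiCl (THF, −78 °C) into {[(2R)-2-tert-butyl-1,3-dioxolan-4-ylidene][2,4,6-tris(methoxymethoxy)phenyl]methoxy}trimethylsilane F3. This neutral silyl enol ether undergoes palladium-catalysed α-arylation with 12 (Pd(dba)2, P(t-Bu)3, CsF, Bu3SnF, toluene, 85 °C). The C-bound palladium enolate forms and reductively eliminates on the face anti to the tert-butyl group, so the fallback comes back to the route at 15.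

Step 9 (Mitsunobu closure on an unprotected hexa-ol). Competing epoxide formation and 5-exo opening to a benzofuranone, or intermolecular etherification, may erode the yield. The fallback sets out from 16 and separates activation from ring closure. Appel bromination of the primary alcohol (PPh3, CBr4, MeCN, 0 °C) gives (2S)-3-bromo-2-hydroxy-2-[4-hydroxy-2-methoxy-5-(2-methylbut-3-en-2-yl)phenyl]-1-(2,4,6-trihydroxyphenyl)propan-1-one F4. Its spatial arrangement is unchanged; the descriptor changes only because CH2Br outranks the carbonyl carbon. K2CO3 in acetone at rt then closes the ether by Williamson displacement at the CH2 carbon, directly or through the terminal epoxide, and the fallback comes back to the route at 17.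

Step 3 (acyl substitution by a hindered, basic aryllithium). Enolisation of ester 5 may win over addition and leave low conversion. The fallback sets out from 5. Reduction with i-Bu2AlH (CH2Cl2, −78 °C) gives (2R,4R)-2-tert-butyl-1,3-dioxolane-4-carbaldehyde F1. Addition of aryllithium 6 (from 2 and n-BuLi, THF, −78 °C) gives [(2R,4R)-2-tert-butyl-1,3-dioxolan-4-yl][2,4,6-tris(methoxymethoxy)phenyl]methanol F2 as a mixture of carbinol epimers, which does not matter. Dess–Martin periodinane oxidation (CH2Cl2, rt) then comes back to the route at 7.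

**Further compounds**
F1 | step 3 | (2R,4R)-2-tert-butyl-1,3-dioxolane-4-carbaldehyde | O=C[C@H]1CO[C@@H](C(C)(C)C)O1
F2 | step 3 | [(2R,4R)-2-tert-butyl-1,3-dioxolan-4-yl][2,4,6-tris(methoxymethoxy)phenyl]methanol (carbinol epimers) | COCOc1cc(OCOC)cc(OCOC)c1C(O)[C@H]1CO[C@@H](C(C)(C)C)O1
F3 | step 7 | {[(2R)-2-tert-butyl-1,3-dioxolan-4-ylidene][2,4,6-tris(methoxymethoxy)phenyl]methoxy}trimethylsilane | C[Si](C)(C)OC(=C1CO[C@@H](C(C)(C)C)O1)c1c(OCOC)cc(OCOC)cc1OCOC
F4 | step 9 | (2S)-3-bromo-2-hydroxy-2-[4-hydroxy-2-methoxy-5-(2-methylbut-3-en-2-yl)phenyl]-1-(2,4,6-trihydroxyphenyl)propan-1-one | Oc1cc(O)c(C(=O)[C@](O)(CBr)c2cc(C(C)(C)C=C)c(O)cc2OC)c(O)c1
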